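The route rests on cutting the bicyclo[3.3.1]nonane core at C2–C3 and C4–C5. Both quaternary bridgeheads C1 and C5 flank the C9 ketone and each bears one more acyl carbon, so removing C3/C4 and joining C2 to C5 leaves a bridged cyclobutane-1,3-dione (C1–C2–C5–C9), formally the head-to-tail dimer of two dialkylketenes. Nickel-catalysed insertion of ethoxyacetylene into that four-membered ring enlarges it in one operation to the six-membered C1–C2–C3–C4–C5–C9 ring, fixes both bridgehead stereocentres relative to C7 and leaves C3–H between a ketone and an enol ether for aroylation. The precursor is a bicyclo[3.1.1]heptane-6,7-dione with C7 as its only stereocentre, closed from a pimelic diacid through its bis(ketene).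

Key step: step 11

Remark: atom labels C1–C9 are those of the target core (C1 prenyl bridgehead, C5 geranyl bridgehead, C7 geranyl methine, C8 gem-dimethyl, C9 bridging ketone); the drawn enol is taken as one tautomer of the enolised triketone, and compounds 5 to 21 are carried as epimer mixtures at the carbons that later become ketene carbons, which is of no consequence.

Step 1
Reactants: 1 3,3-dimethylglutaric anhydride
Product: 2 5-tert-butoxy-3,3-dimethyl-5-oxopentanoic acid
Conditions: t-BuOH, DMAP (cat.), N-hydroxysuccinimide (cat.), Et3N (cat.), PhMe, reflux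
Reagents that add atoms: tert-butanol, CC(C)(C)O
Why: Acyl-transfer-catalysed alcoholysis of the symmetric cyclic anhydride (anhydride ring opening) stops at the half ester, and the tert-butyl ester is chosen because it should survive enolate, hydride and iodination chemistry without lactonising.

Step 2
Reactants: 2 5-tert-butoxy-3,3-dimethyl-5-oxopentanoic acid; 3 prenyl bromide
Product: 5 racemic 4-(tert-butoxycarbonyl)-3,3,7-trimethyloct-6-enoic acid, via dilithium carboxylate ester enolate 4 (not isolated)
Conditions: LiN(i-Pr)2 (2.2 equiv), THF, −78 → −20 °C; 3, −78 → 0 °C; aq. HCl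
Reagents that add atoms: none
Why: After deprotonation of the acid, the second equivalent of base enolises the more acidic ester α-methylene and the enolate is alkylated at the primary carbon of the allylic bromide (enolate alkylation of a half-ester dianion); the new centre is racemic, which does not matter because it becomes a ketene carbon in step 10.

Step 3
Reactants: 5 racemic 4-(tert-butoxycarbonyl)-3,3,7-trimethyloct-6-enoic acid; 6 (S)-4-benzyl-1,3-oxazolidin-2-one
Product: 8 (4S)-4-benzyl-3-[4-(tert-butoxycarbonyl)-3,3,7-trimethyloct-6-enoyl]-1,3-oxazolidin-2-one, via mixed pivalic anhydride 7 (not isolated)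
Conditions: t-BuCOCl, Et3N, THF, −20 °C; then LiCl, 6, −20 °C → rt
Reagents that add atoms: none
Why: Mixed-anhydride N-acylation of the oxazolidinone: the LiCl-activated oxazolidinone should attack the unbranched CH2–C=O of 7 and not the pivaloyl carbonyl, so the auxiliary is attached without touching the ester.

Step 4
Reactants: 8 (4S)-4-benzyl-3-[4-(tert-butoxycarbonyl)-3,3,7-trimethyloct-6-enoyl]-1,3-oxazolidin-2-one; 9 geranyl bromide
Product: 11 (4S)-4-benzyl-3-[(2S)-4-(tert-butoxycarbonyl)-2-[(2E)-3,7-dimethylocta-2,6-dien-1-yl]-3,3,7-trimethyloct-6-enoyl]-1,3-oxazolidin-2-one, via sodium Z-enolate 10 (not isolated)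
Conditions: NaN(SiMe3)2 (1.1 equiv), THF, −78 °C; 9, −78 → −40 °C
Reagents that add atoms: none
Why: Evans asymmetric alkylation: the chelated sodium Z-enolate is shielded on one face by the benzyl group, so geranyl bromide should add from the opposite face and set the (S)-configured α-carbon that becomes C7, while the far less acidic, hindered ester methine is not enolised.

Step 5
Reactants: 11 the geranylated imide
Product: 12 tert-butyl (4S,6E)-4-(hydroxymethyl)-3,3,7,11-tetramethyl-2-(3-methylbut-2-en-1-yl)dodeca-6,10-dienoate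
Conditions: LiBH4, MeOH (1.1 equiv), Et2O, 0 °C
Reagents that add atoms: none
Why: Reductive cleavage of the N-acyl oxazolidinone by LiBH4 (hydride attack at the exocyclic carbonyl) should give the primary alcohol and the recoverable auxiliary under non-enolising conditions, so the new stereocentre is kept and the hindered tert-butyl ester is neither reduced nor lactonised.

Step 6
Reactants: 12 the hydroxy ester
Product: 13 tert-butyl (4S,6E)-4-(iodomethyl)-3,3,7,11-tetramethyl-2-(3-methylbut-2-en-1-yl)dodeca-6,10-dienoate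
Conditions: I2, PPh3, imidazole, CH2Cl2, 0 °C → rt
Reagents that add atoms: iodine, II
Why: Appel-type iodination (alkoxyphosphonium formation, then SN2 displacement by iodide) converts the primary alcohol into the iodide under buffered neutral conditions that leave the alkenes, the ester and the adjacent stereocentre untouched.

Step 7
Reactants: 14 acetic acid; 9 geranyl bromide
Product: 16 (4E)-5,9-dimethyldeca-4,8-dienoic acid, via dilithio acetate 15 (not isolated)
Conditions: LiN(i-Pr)2 (2.1 equiv), THF–DMPU, 0 → 35 °C; 9, 0 °C → rt; aq. HCl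
Reagents that add atoms: none
Why: Alkylation of the acetic acid dianion (enediolate alkylation) occurs by SN2 at the primary allylic carbon with retention of the E double bond and gives the γ,δ-unsaturated acid in one step.

Step 8
Reactants: 13 the iodo ester; 16 (4E)-5,9-dimethyldeca-4,8-dienoic acid
Product: 18 (4R)-7-tert-butoxy-2,4-bis[(2E)-3,7-dimethylocta-2,6-dien-1-yl]-5,5-dimethyl-6-(3-methylbut-2-en-1-yl)-7-oxoheptanoic acid, via dilithium enediolate 17 (not isolated)
Conditions: 16, LiN(i-Pr)2 (2.1 equiv), THF–DMPU, 0 °C; 13, 0 → 40 °C; aq. HCl (pH 3), 0 °C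
Reagents that add atoms: none
Why: Alkylation of a carboxylic acid dianion: the enediolate of 16 is nucleophilic and thermally robust enough to displace the β-branched primary iodide on warming; C7 is not affected, and the new α-centre forms unselectively, which is irrelevant because it becomes a ketene carbon.

Step 9
Reactants: 18 the acid tert-butyl ester
Product: 20 (4R)-4,6-bis[(2E)-3,7-dimethylocta-2,6-dien-1-yl]-3,3-dimethyl-2-(3-methylbut-2-en-1-yl)heptanedioic acid, via bis(trimethylsilyl) ester 19 (not isolated)
Conditions: Me3SiOTf (3 equiv), 2,6-lutidine (4 equiv), CH2Cl2, 0 °C → rt; then pH 5 buffer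
Reagents that add atoms: none
Why: Silyl-triflate-mediated cleavage of the tert-butyl ester by alkyl–oxygen fission (loss of isobutene from the O-silylated ester, buffered by 2,6-lutidine) should free the hindered carboxyl without acyl substitution and without protic acid that could cyclise the polyene; the silyl esters hydrolyse on work-up.

Step 10
Reactants: 20 the pimelic diacid
Product: 23 (3R)-3,5-bis[(2E)-3,7-dimethylocta-2,6-dien-1-yl]-2,2-dimethyl-1-(3-methylbut-2-en-1-yl)bicyclo[3.1.1]heptane-6,7-dione, via bis(acid chloride) 21 (not isolated), via bis(ketene) 22 (not isolated)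
Conditions: Me2C=C(Cl)NMe2 (2.2 equiv), CH2Cl2, 0 °C → rt; then syringe-pump addition to Et3N, PhMe, 110 °C (final 0.003 M)
Reagents that add atoms: none
Why: Dehydrochlorination of the two α-branched acyl chlorides gives tethered dialkylketenes that should undergo the thermal head-to-tail [2+2] ketene dimerisation to the cyclobutane-1,3-dione, the three-atom C6–C7–C8 tether holding each ketene carbonyl carbon over the α-carbon of the other through six-membered arrays while high dilution suppresses intermolecular dimerisation; the two α-centres of 20 disappear and C7 remains the only stereocentre.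

Step 11
Reactants: 23 the bicyclo[3.1.1]heptane-6,7-dione; 24 ethoxyacetylene
Product: 25 (1R,5S,7R)-4-ethoxy-5,7-bis[(2E)-3,7-dimethylocta-2,6-dien-1-yl]-8,8-dimethyl-1-(3-methylbut-2-en-1-yl)bicyclo[3.3.1]non-3-ene-2,9-dione
Conditions: Ni(cod)2 (10 mol%), PCy3 (20 mol%), PhMe, 60 °C; 24 (3 equiv) by syringe pump
Reagents that add atoms: none
Why: Proposed new method: zerovalent nickel should couple one carbonyl of 23 with the alkyne by oxidative cyclisation to an oxanickelacyclopentene (divalent nickel) in which the unsubstituted, nucleophilic alkyne carbon is bonded to the carbonyl carbon (C2–C3); β-carbon elimination, here a strain-relieving retro-aldol-type cleavage of C2–C5 that leaves a nickel enolate of the C9 ketone, and reductive elimination (C4–C5) then release 25 and zerovalent nickel. The closest known reaction type is the nickel-catalysed insertion of internal alkynes into cyclobutanones to give cyclohex-2-enones, which has not been shown for cyclobutane-1,3-diones or for ynol ethers. The six-membered ring C1–C2–C3–C4–C5–C9 is closed not by a cyclisation but by two-carbon enlargement of the four-membered ring, its last bond forming by reductive elimination within a seven-membered nickelacycle. C1 and C5 become stereocentres: their mutual configuration is dictated by the bicyclic frame, and their relation to C7 by which carbonyl bridge is enlarged. The step needs (a) reaction at the bridge anti to the C7 geranyl group, expected because the sector between the syn bridge and the C6–C7–C8 bridge is filled by the geranyl methylene, so the tetrahedral nickelacycle, which must place its O–Ni or alkenyl arm in that sector, should form on the side that faces only the C7 hydrogen, and (b) ethoxy on the carbon that ends at the bridgehead, secured because the terminal alkyne carbon is both the less hindered and the more nucleophilic one. Cleavage of either C–C bond of the chosen carbonyl gives an enol ether of the same trione, and the quaternary bridgeheads leave no β-hydrogen for elimination.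

Step 12
Reactants: 26 3,4-dihydroxybenzoic acid
Product: 27 tert-butyldimethylsilyl 3,4-bis(tert-butyldimethylsilyloxy)benzoate
Conditions: t-BuMe2SiCl (3.3 equiv), imidazole, DMF, rt
Reagents that add atoms: tert-butyldimethylsilyl chloride, CC(C)(C)[Si](C)(C)Cl
Why: Exhaustive silylation of the two phenols and the carboxylic acid (silyl ether and silyl ester formation) masks every acidic proton of the aroyl unit in one operation.

Step 13
Reactants: 27 the tris-silylated acid
Product: 28 3,4-bis(tert-butyldimethylsilyloxy)benzoyl chloride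
Conditions: (COCl)2, DMF (cat.), CH2Cl2, 0 °C → rt
Reagents that add atoms: oxalyl chloride, O=C(Cl)C(Cl)=O
Why: The silyl ester is converted directly into the acyl chloride by the chloroiminium salt formed from oxalyl chloride and DMF (Vilsmeier-type activation) with release of silyl chloride and no hydrogen chloride, so the aryl silyl ethers should survive.

Step 14
Reactants: 25 the ethyl enol ether; 28 3,4-bis(tert-butyldimethylsilyloxy)benzoyl chloride
Product: 30 (1S,5S,7R)-3-[3,4-bis(tert-butyldimethylsilyloxy)benzoyl]-4-ethoxy-5,7-bis[(2E)-3,7-dimethylocta-2,6-dien-1-yl]-8,8-dimethyl-1-(3-methylbut-2-en-1-yl)bicyclo[3.3.1]non-3-ene-2,9-dione, via C3-lithio enol ether 29 (not isolated)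
Conditions: lithium 2,2,6,6-tetramethylpiperidide, THF, −78 °C; then 28, −78 → 0 °C
Reagents that add atoms: none
Why: Directed vinylic deprotonation followed by acylation: with both bridgeheads quaternary, the C3–H of the β-alkoxy enone is the only acidic position, the hindered amide base removes it without adding to a carbonyl, and the vinyllithium is acylated by the aroyl chloride, a sequence established for enol ethers of bicyclo[3.3.1]nonane-2,4,9-triones; no stereocentre is involved.

Step 15
Reactants: 30 the silylated aroyl enol ether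
Product: 31 (1S,5S,7R)-3-(3,4-dihydroxybenzoyl)-4-hydroxy-5,7-bis[(2E)-3,7-dimethylocta-2,6-dien-1-yl]-8,8-dimethyl-1-(3-methylbut-2-en-1-yl)bicyclo[3.3.1]non-3-ene-2,9-dione
Conditions: LiOH, dioxane–H2O (degassed), 80 °C; then aq. HCl to pH 3
Reagents that add atoms: lithium hydroxide, [Li+].[OH-]
Why: Hydroxide cleaves both aryl silyl ethers at silicon and replaces ethoxide at C4 by conjugate addition–elimination on the doubly acyl-activated vinylogous ester (vinylogous ester hydrolysis), and acidification gives the enolised triketone; C1 and C5 are quaternary and C7 is remote from any carbonyl, so no stereocentre can epimerise.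

Compound list
1 | 3,3-dimethylglutaric anhydride | CC1(C)CC(=O)OC(=O)C1 | starting material
2 | 5-tert-butoxy-3,3-dimethyl-5-oxopentanoic acid | CC(C)(C)OC(=O)CC(C)(C)CC(=O)O | intermediate
3 | prenyl bromide (1-bromo-3-methylbut-2-ene) | CC(C)=CCBr | starting material
4 | dilithium carboxylate ester enolate of 2 | [Li+].[Li+].[O-]C(=O)CC(C)(C)C=C([O-])OC(C)(C)C | intermediate
5 | racemic 4-(tert-butoxycarbonyl)-3,3,7-trimethyloct-6-enoic acid | CC(C)=CCC(C(=O)OC(C)(C)C)C(C)(C)CC(=O)O | intermediate
6 | (S)-4-benzyl-1,3-oxazolidin-2-one | O=C1N[C@@H](Cc2ccccc2)CO1 | starting material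
7 | mixed pivalic anhydride of 5 | CC(C)=CCC(C(=O)OC(C)(C)C)C(C)(C)CC(=O)OC(=O)C(C)(C)C | intermediate
8 | (4S)-4-benzyl-3-[4-(tert-butoxycarbonyl)-3,3,7-trimethyloct-6-enoyl]-1,3-oxazolidin-2-one (both epimers at the prenyl-bearing carbon) | CC(C)=CCC(C(=O)OC(C)(C)C)C(C)(C)CC(=O)N1[C@@H](Cc2ccccc2)COC1=O | intermediate
9 | geranyl bromide ((2E)-1-bromo-3,7-dimethylocta-2,6-diene) | CC(C)=CCC/C(C)=C/CBr | starting material
10 | sodium Z-enolate of 8 | [Na+].CC(C)=CCC(C(=O)OC(C)(C)C)C(C)(C)/C=C(\[O-])N1[C@@H](Cc2ccccc2)COC1=O | intermediate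
11 | (4S)-4-benzyl-3-[(2S)-4-(tert-butoxycarbonyl)-2-[(2E)-3,7-dimethylocta-2,6-dien-1-yl]-3,3,7-trimethyloct-6-enoyl]-1,3-oxazolidin-2-one | CC(C)=CCC/C(C)=C/C[C@@H](C(C)(C)C(CC=C(C)C)C(=O)OC(C)(C)C)C(=O)N1[C@@H](Cc2ccccc2)COC1=O | intermediate
12 | tert-butyl (4S,6E)-4-(hydroxymethyl)-3,3,7,11-tetramethyl-2-(3-methylbut-2-en-1-yl)dodeca-6,10-dienoate | CC(C)=CCC/C(C)=C/C[C@@H](C(C)(C)C(CC=C(C)C)C(=O)OC(C)(C)C)CO | intermediate
13 | tert-butyl (4S,6E)-4-(iodomethyl)-3,3,7,11-tetramethyl-2-(3-methylbut-2-en-1-yl)dodeca-6,10-dienoate | CC(C)=CCC/C(C)=C/C[C@@H](C(C)(C)C(CC=C(C)C)C(=O)OC(C)(C)C)CI | intermediate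
14 | acetic acid | CC(=O)O | starting material
15 | dilithio acetate (enediolate) | [Li+].[Li+].C=C([O-])[O-] | intermediate
16 | (4E)-5,9-dimethyldeca-4,8-dienoic acid | CC(C)=CCC/C(C)=C/CCC(=O)O | intermediate
17 | dilithium enediolate of 16 | [Li+].[Li+].CC(C)=CCC/C(C)=C/CC=C([O-])[O-] | intermediate
18 | (4R)-7-tert-butoxy-2,4-bis[(2E)-3,7-dimethylocta-2,6-dien-1-yl]-5,5-dimethyl-6-(3-methylbut-2-en-1-yl)-7-oxoheptanoic acid | CC(C)=CCC/C(C)=C/C[C@@H](C(C)(C)C(CC=C(C)C)C(=O)OC(C)(C)C)CC(C/C=C(\C)CCC=C(C)C)C(=O)O | intermediate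
19 | bis(trimethylsilyl) ester of 20 | CC(C)=CCC/C(C)=C/C[C@@H](C(C)(C)C(CC=C(C)C)C(=O)O[Si](C)(C)C)CC(C/C=C(\C)CCC=C(C)C)C(=O)O[Si](C)(C)C | intermediate
20 | (4R)-4,6-bis[(2E)-3,7-dimethylocta-2,6-dien-1-yl]-3,3-dimethyl-2-(3-methylbut-2-en-1-yl)heptanedioic acid | CC(C)=CCC/C(C)=C/C[C@@H](C(C)(C)C(CC=C(C)C)C(=O)O)CC(C/C=C(\C)CCC=C(C)C)C(=O)O | intermediate
21 | bis(acid chloride) of 20 | CC(C)=CCC/C(C)=C/C[C@@H](C(C)(C)C(CC=C(C)C)C(Cl)=O)CC(C/C=C(\C)CCC=C(C)C)C(Cl)=O | intermediate
22 | bis(ketene) derived from 21 | CC(C)=CCC/C(C)=C/C[C@@H](C(C)(C)C(CC=C(C)C)=C=O)CC(C/C=C(\C)CCC=C(C)C)=C=O | intermediate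
23 | (3R)-3,5-bis[(2E)-3,7-dimethylocta-2,6-dien-1-yl]-2,2-dimethyl-1-(3-methylbut-2-en-1-yl)bicyclo[3.1.1]heptane-6,7-dione | CC(C)=CCC/C(C)=C/C[C@@H]1CC2(C/C=C(\C)CCC=C(C)C)C(=O)C(CC=C(C)C)(C2=O)C1(C)C | intermediate
24 | ethoxyacetylene | CCOC#C | starting material
25 | (1R,5S,7R)-4-ethoxy-5,7-bis[(2E)-3,7-dimethylocta-2,6-dien-1-yl]-8,8-dimethyl-1-(3-methylbut-2-en-1-yl)bicyclo[3.3.1]non-3-ene-2,9-dione | CC(C)=CCC/C(C)=C/C[C@@H]1C[C@]2(C/C=C(\C)CCC=C(C)C)C(=O)[C@@](CC=C(C)C)(C(=O)C=C2OCC)C1(C)C | intermediate
26 | 3,4-dihydroxybenzoic acid | O=C(O)c1ccc(O)c(O)c1 | starting material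
27 | tert-butyldimethylsilyl 3,4-bis(tert-butyldimethylsilyloxy)benzoate | CC(C)(C)[Si](C)(C)OC(=O)c1ccc(O[Si](C)(C)C(C)(C)C)c(O[Si](C)(C)C(C)(C)C)c1 | intermediate
28 | 3,4-bis(tert-butyldimethylsilyloxy)benzoyl chloride | CC(C)(C)[Si](C)(C)Oc1ccc(C(Cl)=O)cc1O[Si](C)(C)C(C)(C)C | intermediate
29 | C3-lithio derivative of 25 | CC(C)=CCC/C(C)=C/C[C@@H]1C[C@]2(C/C=C(\C)CCC=C(C)C)C(=O)[C@@](CC=C(C)C)(C(=O)C([Li])=C2OCC)C1(C)C | intermediate
30 | (1S,5S,7R)-3-[3,4-bis(tert-butyldimethylsilyloxy)benzoyl]-4-ethoxy-5,7-bis[(2E)-3,7-dimethylocta-2,6-dien-1-yl]-8,8-dimethyl-1-(3-methylbut-2-en-1-yl)bicyclo[3.3.1]non-3-ene-2,9-dione | CC(C)=CCC/C(C)=C/C[C@@H]1C[C@]2(C/C=C(\C)CCC=C(C)C)C(=O)[C@@](CC=C(C)C)(C(=O)C(C(=O)c3ccc(O[Si](C)(C)C(C)(C)C)c(O[Si](C)(C)C(C)(C)C)c3)=C2OCC)C1(C)C | intermediate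
31 | (1S,5S,7R)-3-(3,4-dihydroxybenzoyl)-4-hydroxy-5,7-bis[(2E)-3,7-dimethylocta-2,6-dien-1-yl]-8,8-dimethyl-1-(3-methylbut-2-en-1-yl)bicyclo[3.3.1]non-3-ene-2,9-dione (CNP0125932.1) | CC(C)=CCC/C(C)=C/C[C@@H]1C[C@]2(C/C=C(\C)CCC=C(C)C)C(=O)[C@@](CC=C(C)C)(C(=O)C(C(=O)c3ccc(O)c(O)c3)=C2O)C1(C)C | target

Total step count: 15. Longest linear sequence: 12 steps (steps 1–6, 8–11, 14 and 15); steps 7, 12 and 13 are side branches.

Steps most likely to fail

1. Step 11 (proposed method). Nickel-mediated oligomerisation of the terminal ynol ether may outrun oxidative cyclisation at the hindered carbonyl. The catalyst may also discriminate poorly between the two carbonyl bridges, which would lead into the C7-epimeric series, or the phosphine may open the strained dione. The fallback uses known chemistry, sets out from 23 and comes back at 25. Hydroxide opens the cyclobutanedione and the resulting β-keto acid decarboxylates (KOH, aqueous EtOH, reflux; then H3O+) to the cyclohexanone F1, in which both former bridgeheads are CH centres again. Kinetic enolisation and silylation (LiN(i-Pr)2, t-BuMe2SiCl, THF–DMPU) should give the silyl enol ether F2. Effenberger-type annulation with malonyl dichloride, followed by KOH and BnEt3NCl, should build the bicyclic trione F3, the malonyl bridge being delivered anti to the C7 substituent as is known for enol ethers of 4-substituted 2,6-dialkylcyclohexanones. O-Ethylation (HC(OEt)3, TsOH cat., EtOH) should give 25 together with its regioisomeric enol ether F4; both can enter step 14 because they converge in step 15.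

2. Step 10. The less hindered ketene forms first and may add to the 2,3-double bond of the C7 geranyl group through its own three-atom tether (intramolecular ketene–alkene cycloaddition) before the hindered ketene is available. O-acylation to a β-lactone-type dimer and intermolecular oligomerisation are further ways to lose material. The fallback sets out from 18 and comes back at 23; it needs only the hindered ketene and offers it a far more nucleophilic partner. The free acid of 18 is reduced through its mixed carbonic anhydride (i-BuOCOCl, N-methylmorpholine; then NaBH4) to the alcohol F5 and oxidised with Dess–Martin periodinane to the aldehyde F6. Excess t-BuMe2SiOTf with Et3N should form the silyl enol ether and turn the tert-butyl ester into a silyl ester, which brief treatment with K2CO3 in MeOH cleaves to the acid F7. Acid chloride formation (Me2C=C(Cl)NMe2) and Et3N in hot toluene then generate one ketene, which the enol ether should trap in a crossed intramolecular [2+2] cycloaddition (ketene carbonyl carbon to the geranyl-bearing enol carbon, ketene α-carbon to the silyloxy carbon). This gives the silyloxy ketone F8 as a diastereomer mixture of no consequence. HF·pyridine gives the hydroxy ketone F9, and Dess–Martin oxidation gives 23.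

3. Step 8. Substitution at the β-branched iodide next to a quaternary carbon may be slow, so that elimination by the strongly basic enediolate, or lactonisation of the iodo ester with loss of isobutene, takes over. The fallback sets out from 13 and comes back at 18; it replaces the enediolate by a malonic ester synthesis. The softer, less basic sodium enolate of diethyl malonate (NaH, DMF, 60 °C) should displace the iodide to give the malonate F10. A second alkylation with the reactive geranyl bromide 9 (NaH, THF) gives the quaternary malonate F11. Saponification of the two ethyl esters (KOH, aqueous EtOH; the tert-butyl ester is inert) gives the malonic acid F12, and thermal decarboxylation (PhMe, 110 °C) gives 18.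

Further compounds
F1 | step 11 | (4R)-2,4-bis[(2E)-3,7-dimethylocta-2,6-dien-1-yl]-5,5-dimethyl-6-(3-methylbut-2-en-1-yl)cyclohexan-1-one (epimers at C2 and C6) | CC(C)=CCC/C(C)=C/C[C@@H]1CC(C/C=C(\C)CCC=C(C)C)C(=O)C(CC=C(C)C)C1(C)C
F2 | step 11 | tert-butyldimethylsilyl enol ether of F1 with the double bond toward the geranyl-bearing α-carbon | CC(C)=CCC/C(C)=C/C[C@@H]1CC(C/C=C(\C)CCC=C(C)C)=C(O[Si](C)(C)C(C)(C)C)C(CC=C(C)C)C1(C)C
F3 | step 11 | (1R,5S,7R)-4-hydroxy-5,7-bis[(2E)-3,7-dimethylocta-2,6-dien-1-yl]-8,8-dimethyl-1-(3-methylbut-2-en-1-yl)bicyclo[3.3.1]non-3-ene-2,9-dione (enol of the 2,4,9-trione) | CC(C)=CCC/C(C)=C/C[C@@H]1C[C@]2(C/C=C(\C)CCC=C(C)C)C(=O)[C@@](CC=C(C)C)(C(=O)C=C2O)C1(C)C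
F4 | step 11 | regioisomer of 25 with the ethoxy group on the carbon next to the prenyl-bearing bridgehead and the enone carbonyl next to the geranyl-bearing bridgehead, same configuration at both bridgeheads and C7 | CC(C)=CCC/C(C)=C/C[C@@H]1C[C@]2(C/C=C(\C)CCC=C(C)C)C(=O)[C@@](CC=C(C)C)(C(OCC)=CC2=O)C1(C)C
F5 | step 10 | tert-butyl ester of 18 with the free carboxyl reduced to CH2OH | CC(C)=CCC/C(C)=C/C[C@@H](C(C)(C)C(CC=C(C)C)C(=O)OC(C)(C)C)CC(C/C=C(\C)CCC=C(C)C)CO
F6 | step 10 | aldehyde from F5 | CC(C)=CCC/C(C)=C/C[C@@H](C(C)(C)C(CC=C(C)C)C(=O)OC(C)(C)C)CC(C/C=C(\C)CCC=C(C)C)C=O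
F7 | step 10 | carboxylic acid bearing the tert-butyldimethylsilyl enol ether of the F6 aldehyde (E/Z mixture) | CC(C)=CCC/C(C)=C/C[C@@H](C(C)(C)C(CC=C(C)C)C(=O)O)CC(C/C=C(\C)CCC=C(C)C)=CO[Si](C)(C)C(C)(C)C
F8 | step 10 | (3R)-7-(tert-butyldimethylsilyloxy)-3,5-bis[(2E)-3,7-dimethylocta-2,6-dien-1-yl]-2,2-dimethyl-1-(3-methylbut-2-en-1-yl)bicyclo[3.1.1]heptan-6-one (diastereomer mixture) | CC(C)=CCC/C(C)=C/C[C@@H]1CC2(C/C=C(\C)CCC=C(C)C)C(O[Si](C)(C)C(C)(C)C)C(CC=C(C)C)(C2=O)C1(C)C
F9 | step 10 | (3R)-7-hydroxy analogue of F8 | CC(C)=CCC/C(C)=C/C[C@@H]1CC2(C/C=C(\C)CCC=C(C)C)C(O)C(CC=C(C)C)(C2=O)C1(C)C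
F10 | step 8 | diethyl malonate alkylated by 13 at its central carbon | CC(C)=CCC/C(C)=C/C[C@@H](C(C)(C)C(CC=C(C)C)C(=O)OC(C)(C)C)CC(C(=O)OCC)C(=O)OCC
F11 | step 8 | F10 carrying an additional geranyl group on the malonate carbon | CC(C)=CCC/C(C)=C/C[C@@H](C(C)(C)C(CC=C(C)C)C(=O)OC(C)(C)C)CC(C/C=C(\C)CCC=C(C)C)(C(=O)OCC)C(=O)OCC
F12 | step 8 | malonic acid from F11 (tert-butyl ester retained) | CC(C)=CCC/C(C)=C/C[C@@H](C(C)(C)C(CC=C(C)C)C(=O)OC(C)(C)C)CC(C/C=C(\C)CCC=C(C)C)(C(=O)O)C(=O)O
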